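**Plan**
- The target is an achiral, C2-symmetric chain of six rings joined by five CH2 groups: ring A (butyrylfilicinic acid), rings B, C, D, E (butyrylphloroglucinols), ring F (butyrylfilicinic acid).
- Cuts, in order: the bond from the B/C bridge CH2 to ring C (giving rings A–B with that CH2, and the tetramer of rings C–F); in the tetramer, the bond from the C/D bridge CH2 to ring C, then the bond from the D/E bridge CH2 to ring E; the A/B bridge (the same bond as the F/E bridge); then the two C-methyl groups and the butanoyl group, back to phloroglucinol.
- Enabling feature: every bridge CH2 sits on a ring carbon flanked by two C–OH carbons, so a dimethylamino group on that CH2 is expelled to give an o-quinone methide. Ring C of the tetramer has exactly one unsubstituted carbon, also between two C–OH carbons, as its only carbon nucleophile; joining the two copies the presumed biosynthetic methylene bridging.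
- Forward: phloroglucinol → butyrylphloroglucinol → butyrylfilicinic acid → its Mannich base → the filicinic acid–phloroglucinol dimer, which serves both as rings A–B and as rings F–E. One portion is armed with CH2NMe2 on ring B. The other is extended by the bis-Mannich base of butyrylphloroglucinol (ring D) and then by butyrylphloroglucinol (ring C) to the tetramer. The two are joined last.
- Stereochemistry: none to set; the target has no stereocentre and no stereogenic double bond.

Key step: step 9

Assumption: the triketone rings and the Mannich bases are written as the neutral enol and amine forms used in the target SMILES; in the flask they are mobile tautomers and inner salts of the same compounds.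

**Step 1**
Reactants: 1 phloroglucinol; 2 butanoyl chloride
Product: 3 butyrylphloroglucinol (1-(2,4,6-trihydroxyphenyl)butan-1-one)
Conditions: AlCl3 (4 equiv), PhNO2/CH2Cl2, 0 °C → 40 °C; ice/aq. HCl
Reagents that add atoms: none
Why: Friedel–Crafts acylation of the very electron-rich triol, which should stop at the monoketone because the first ketone, held as an aluminium chelate, deactivates the ring while 2 is limiting.

**Step 2**
Reactants: 3 butyrylphloroglucinol
Product: 4 butyrylfilicinic acid (2-butanoyl-3,5-dihydroxy-4,4-dimethylcyclohexa-2,5-dien-1-one)
Conditions: NaOMe (3 equiv), MeI (2.1 equiv), MeOH, 0 °C → rt; aq. HCl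
Reagents that add atoms: iodomethane CI
Why: Dearomatising double C-methylation of the phloroglucinol anion, in which the 3-methyl intermediate is methylated again at the same electron-rich carbon in competition with the other free carbon, and the gem-dimethyl triketone, a strong vinylogous acid with a poorly nucleophilic anion, should accumulate and be separable from the 3,5-dimethyl and trimethyl by-products.

**Step 3**
Reactants: 4 butyrylfilicinic acid
Product: 5 filicinic acid Mannich base (2-butanoyl-6-[(dimethylamino)methyl]-3,5-dihydroxy-4,4-dimethylcyclohexa-2,5-dien-1-one)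
Conditions: CH2(NMe2)2 (1.1 equiv), CH2Cl2, 0 °C → rt
Reagents that add atoms: bis(dimethylamino)methane CN(C)CN(C)C
Why: Mannich reaction in which the acidic triketone protonates the aminal, the CH2=NMe2+ released is captured at C6, the only unsubstituted ring carbon, and the product is stabilised as an inner salt.

**Step 4**
Reactants: 5 filicinic acid Mannich base; 3 butyrylphloroglucinol (4 equiv)
Product: 7 filicinic acid–phloroglucinol dimer (2-butanoyl-6-[(3-butanoyl-2,4,6-trihydroxyphenyl)methyl]-3,5-dihydroxy-4,4-dimethylcyclohexa-2,5-dien-1-one), via methylidene trione 6 (not isolated)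
Conditions: 1,4-dioxane, 70 °C, Ar stream
Reagents that add atoms: none
Why: Elimination–addition (retro-Mannich loss of Me2NH, then Michael addition) in which the cross-conjugated methylidene trione 6 is attacked by a free ring carbon of 3 and the adduct rearomatises, the excess of 3 keeping the remaining free carbon of the product from reacting again.

**Step 5**
Reactants: 7 filicinic acid–phloroglucinol dimer (the portion that becomes rings A–B)
Product: 8 armed A–B dimer (2-butanoyl-6-({3-butanoyl-5-[(dimethylamino)methyl]-2,4,6-trihydroxyphenyl}methyl)-3,5-dihydroxy-4,4-dimethylcyclohexa-2,5-dien-1-one)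
Conditions: CH2(NMe2)2 (1.2 equiv), CH2Cl2, 0 °C → rt
Reagents that add atoms: bis(dimethylamino)methane CN(C)CN(C)C
Why: Mannich reaction (electrophilic aromatic aminomethylation) with a single possible site, since the phloroglucinol ring has one unsubstituted carbon flanked by two OH groups and the filicinic acid ring has none, the iminium ion being released from the aminal by the acidic filicinic acid enol.

**Step 6**
Reactants: 3 butyrylphloroglucinol
Product: 9 bis-Mannich base of butyrylphloroglucinol (1-{3,5-bis[(dimethylamino)methyl]-2,4,6-trihydroxyphenyl}butan-1-one)
Conditions: CH2(NMe2)2 (2.5 equiv), AcOH (0.1 equiv), THF, 0 °C → rt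
Reagents that add atoms: bis(dimethylamino)methane CN(C)CN(C)C
Why: Twofold Mannich reaction at the two equivalent unsubstituted carbons of 3, in which the excess of aminal at low temperature should carry the mono-Mannich base on to the bis-base before it can lose amine, so that the product has no free ring carbon and cannot condense with itself.

**Step 7**
Reactants: 9 bis-Mannich base of butyrylphloroglucinol (3 equiv); 7 filicinic acid–phloroglucinol dimer (the portion that becomes rings F–E)
Product: 11 armed trimer of rings F–E–D with CH2NMe2 on ring D (2-butanoyl-6-{[3-butanoyl-5-({3-butanoyl-5-[(dimethylamino)methyl]-2,4,6-trihydroxyphenyl}methyl)-2,4,6-trihydroxyphenyl]methyl}-3,5-dihydroxy-4,4-dimethylcyclohexa-2,5-dien-1-one), via o-quinone methide 10 (not isolated)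
Conditions: 1,4-dioxane, 65 °C, sealed vessel; aq. NaH2PO4 wash to remove excess 9
Reagents that add atoms: none
Why: o-Quinone methide elimination–addition (Michael / Friedel–Crafts alkylation) in which 9 loses Me2NH to give 10 and the single free ring carbon of 7 adds to its exocyclic CH2, the excess of 9 ensuring that 7 is consumed by 10 and not by the remaining arm of the product, while the amine kept in the closed vessel returns idle 10 to 9.

**Step 8**
Reactants: 11 armed trimer of rings F–E–D; 3 butyrylphloroglucinol (5 equiv)
Product: 13 tetramer of rings C–D–E–F with one free carbon on ring C, via trimer o-quinone methide 12 (not isolated)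
Conditions: 1,4-dioxane, 80 °C, Ar stream; dilute aq. HCl wash
Reagents that add atoms: none
Why: The same o-quinone methide elimination–addition, in which 11 loses Me2NH to give 12 and a free ring carbon of 3 adds to the exocyclic CH2 and rearomatises as ring C, the excess of 3 keeping the one remaining free carbon of 13 from reacting again.

**Step 9**
Reactants: 13 tetramer of rings C–D–E–F; 8 armed A–B dimer (1.1 equiv)
Product: 15 target hexamer, via o-quinone methide 14 (not isolated)
Conditions: 1,4-dioxane, 90 °C, Ar stream; dilute aq. HCl wash
Reagents that add atoms: none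
Why: Mechanism: a proton shift in the inner salt of 8 places phenoxide character on an oxygen flanking the ring B side chain, Me2NH is expelled in an E1cB step to give o-quinone methide 14, the single unsubstituted carbon of ring C in 13 adds to the exocyclic CH2 in a Michael addition, and tautomerisation of the resulting cyclohexadienone restores both aromatic rings. The closest known reaction type is the elimination–addition alkylation of phenols and acylphloroglucinols by phenolic Mannich bases (o-quinone methide Friedel–Crafts alkylation), the laboratory counterpart of the presumed biosynthetic methylene bridging. No ring is closed and no stereocentre is formed, so there is no mode of closure and no facial control to secure. The step needs site selectivity, which the substrates supply: 13 has only one ring carbon bearing hydrogen, 8 and 14 have none and cannot self-condense, and O-alkylation is reversible under the thermal conditions while C-alkylation is fixed by rearomatisation. It also needs the four existing CH2 bridges to stay in place, which should be secured by the base-free, near-neutral medium, the argon stream that removes Me2NH, and the far greater leaving ability of the ammonium group compared with a carbon leaving group.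

**Compound list**
1 | phloroglucinol (benzene-1,3,5-triol) | Oc1cc(O)cc(O)c1 | starting material
2 | butanoyl chloride | CCCC(=O)Cl | starting material
3 | butyrylphloroglucinol, 1-(2,4,6-trihydroxyphenyl)butan-1-one | CCCC(=O)c1c(O)cc(O)cc1O | intermediate
4 | butyrylfilicinic acid, 2-butanoyl-3,5-dihydroxy-4,4-dimethylcyclohexa-2,5-dien-1-one | CCCC(=O)C1=C(O)C(C)(C)C(O)=CC1=O | intermediate
5 | filicinic acid Mannich base, 2-butanoyl-6-[(dimethylamino)methyl]-3,5-dihydroxy-4,4-dimethylcyclohexa-2,5-dien-1-one | CCCC(=O)C1=C(O)C(C)(C)C(O)=C(CN(C)C)C1=O | intermediate
6 | methylidene trione (not isolated), 2-butanoyl-3-hydroxy-4,4-dimethyl-6-methylidenecyclohex-2-ene-1,5-dione | CCCC(=O)C1=C(O)C(C)(C)C(=O)C(=C)C1=O | intermediate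
7 | filicinic acid–phloroglucinol dimer (rings A–B and rings F–E), 2-butanoyl-6-[(3-butanoyl-2,4,6-trihydroxyphenyl)methyl]-3,5-dihydroxy-4,4-dimethylcyclohexa-2,5-dien-1-one | CCCC(=O)C1=C(O)C(C)(C)C(O)=C(Cc2c(O)cc(O)c(C(=O)CCC)c2O)C1=O | intermediate
8 | armed A–B dimer, as 7 with CH2NMe2 on the free carbon of ring B | CCCC(=O)C1=C(O)C(C)(C)C(O)=C(Cc2c(O)c(CN(C)C)c(O)c(C(=O)CCC)c2O)C1=O | intermediate
9 | bis-Mannich base of butyrylphloroglucinol, 1-{3,5-bis[(dimethylamino)methyl]-2,4,6-trihydroxyphenyl}butan-1-one | CCCC(=O)c1c(O)c(CN(C)C)c(O)c(CN(C)C)c1O | intermediate
10 | o-quinone methide from 9 (not isolated), 2-butanoyl-4-[(dimethylamino)methyl]-3,5-dihydroxy-6-methylidenecyclohexa-2,4-dien-1-one | CCCC(=O)C1=C(O)C(CN(C)C)=C(O)C(=C)C1=O | intermediate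
11 | armed trimer: butyrylfilicinic acid ring F–CH2–ring E–CH2–ring D, rings E and D being butyrylphloroglucinols and ring D carrying CH2NMe2 on its last ring carbon | CCCC(=O)C1=C(O)C(C)(C)C(O)=C(Cc2c(O)c(Cc3c(O)c(CN(C)C)c(O)c(C(=O)CCC)c3O)c(O)c(C(=O)CCC)c2O)C1=O | intermediate
12 | trimer o-quinone methide from 11 (not isolated): ring D as 2-butanoyl-3,5-dihydroxy-6-methylidenecyclohexa-2,4-dien-1-one carrying the ring E–CH2 group at C4 | CCCC(=O)C1=C(O)C(C)(C)C(O)=C(Cc2c(O)c(CC3=C(O)C(=C)C(=O)C(C(=O)CCC)=C3O)c(O)c(C(=O)CCC)c2O)C1=O | intermediate
13 | tetramer: butyrylfilicinic acid ring F–CH2–ring E–CH2–ring D–CH2–ring C, rings C–E being butyrylphloroglucinols and ring C keeping one unsubstituted carbon | CCCC(=O)C1=C(O)C(C)(C)C(O)=C(Cc2c(O)c(Cc3c(O)c(Cc4c(O)cc(O)c(C(=O)CCC)c4O)c(O)c(C(=O)CCC)c3O)c(O)c(C(=O)CCC)c2O)C1=O | intermediate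
14 | o-quinone methide from 8 (not isolated): ring B as 2-butanoyl-3,5-dihydroxy-6-methylidenecyclohexa-2,4-dien-1-one carrying the ring A–CH2 group at C4 | CCCC(=O)C1=C(O)C(C)(C)C(O)=C(CC2=C(O)C(=C)C(=O)C(C(=O)CCC)=C2O)C1=O | intermediate
15 | target hexamer CNP0237140.0 (rings A–F, achiral) | CCCC(=O)C1=C(O)C(C)(C)C(O)=C(Cc2c(O)c(Cc3c(O)c(Cc4c(O)c(Cc5c(O)c(CC6=C(O)C(C)(C)C(O)=C(C(=O)CCC)C6=O)c(O)c(C(=O)CCC)c5O)c(O)c(C(=O)CCC)c4O)c(O)c(C(=O)CCC)c3O)c(O)c(C(=O)CCC)c2O)C1=O | target

**Step count**
Total steps: 9. Longest linear sequence: 7 steps (steps 1, 2, 3, 4, 7, 8, 9 from phloroglucinol). Step 5 is a one-step branch from 7, and step 6 is a one-step branch from 3.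

**Steps most likely to fail**

Step 9. The risk is reversible cleavage of the CH2 bridges (retro-Michael opening to quinone methides and recombination) in the warm medium that still holds some amine, which would scramble the chain lengths. The fallback uses the C2 symmetry and sets out from 8. Heating 8 with an excess of 3 in 1,4-dioxane (the reaction type of step 4) should give the A–B–C trimer F1, which has a single free carbon on its terminal ring. Two molecules of the A–B–C trimer F1 are then joined through the central CH2 with formaldehyde (0.5 equiv) in cold dilute aqueous KOH for a few minutes, followed by immediate acidification. This forms the C/D bridge last, at 0 °C and on a substrate with one reactive site, and comes back to the route at 15.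

Step 7. The risk is loss of mono-selectivity on the two equivalent arms of 9, so that both arms capture a molecule of 7, together with self-addition of the quinone methide when the nucleophile runs short. The fallback moves the leaving group to the other partner and sets out from 3. Condensation of 3 (in excess) with formaldehyde (0.25 equiv) in cold 1 % aqueous KOH for a few minutes, then acid, should give methylenebis(butyrylphloroglucinol) F2, the unit of rings C–D with two equivalent free carbons. Heating 8 with methylenebis(butyrylphloroglucinol) F2 (3 equiv) in 1,4-dioxane forms 14 in the flask, which is captured by one free carbon of F2, so that the two rings of 8 become rings F and E. The fallback leaves out 11 and step 8 and comes back to the route at 13.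

Step 3. The risk is premature loss of Me2NH from the triketone Mannich base while 4 is still present, so that 6 is captured by a second molecule of 4 and the symmetric bis(filicinic acid)methane forms instead of 5. The fallback sets out from 4 and masks the methylidene trione with sulfur. Three-component condensation of 4 with formaldehyde and thiophenol (cat. Et3N, EtOH, rt) should give the phenylsulfanylmethyl triketone F3, because thiophenol outcompetes the enol of 4 for 6. Oxidation of the phenylsulfanylmethyl triketone F3 with NaIO4 (MeOH/H2O, 0 °C) gives the sulfoxide F4 (racemic at sulfur). Warming the sulfoxide F4 with an excess of 3 in 1,4-dioxane expels benzenesulfenic acid, forms 6 in the flask and comes back to the route at 7.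

**Further compounds**
F1 | step 9 | A–B–C trimer: butyrylfilicinic acid ring–CH2–butyrylphloroglucinol ring–CH2–butyrylphloroglucinol ring with one free ring carbon | CCCC(=O)C1=C(O)C(C)(C)C(O)=C(Cc2c(O)c(Cc3c(O)cc(O)c(C(=O)CCC)c3O)c(O)c(C(=O)CCC)c2O)C1=O
F2 | step 7 | methylenebis(butyrylphloroglucinol), bis(3-butanoyl-2,4,6-trihydroxyphenyl)methane | CCCC(=O)c1c(O)cc(O)c(Cc2c(O)cc(O)c(C(=O)CCC)c2O)c1O
F3 | step 3 | 2-butanoyl-3,5-dihydroxy-4,4-dimethyl-6-[(phenylsulfanyl)methyl]cyclohexa-2,5-dien-1-one | CCCC(=O)C1=C(O)C(C)(C)C(O)=C(CSc2ccccc2)C1=O
F4 | step 3 | 2-butanoyl-3,5-dihydroxy-4,4-dimethyl-6-[(phenylsulfinyl)methyl]cyclohexa-2,5-dien-1-one (racemic at sulfur) | CCCC(=O)C1=C(O)C(C)(C)C(O)=C(CS(=O)c2ccccc2)C1=O
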